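(The numbers of this flask were chosen freely.)

- In a one-step world of step 2 by itself, with its equilibrium constant times starting substrate at 33, target looked to me like a product that stays.

    substrate ⇌ other conformer (K1 = 0.49, k1 = 9.5 × 10⁻⁴ /s)
    substrate + reagent ⇌ target (K2 = 33 /M, k2 = 0.0050 /M/s)
    reagent + other conformer → isomer of the product (k3 = 0.046 /M/s)

| flask | substrate | reagent | other conformer | time | remark |
|---|---|---|---|---|---|
| Monday's | 1.0 M | 0.800 M (fed, over 0.500 h) | 0.250 M | 1.0 h | a stirred flask in which reagent is dosed at a steady rate over 0.500 h without added volume, worked up at 1.0 h |
| Thursday's | 1.0 M | 0.800 M | 0.250 M (fed, over 0.500 h) | 1.0 h | all but other conformer at the start; other conformer goes in evenly over 0.500 h, the run ends at 1.0 h |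
| Wednesday's | 1.0 M | 0.800 M | 0.250 M | 1.0 h | a closed flask charged with all of it at once and left for 1.0 h |
| Saturday's | 1.0 M | 0.800 M | 0.250 M |  | a single well-mixed tank run continuously and read at steady state, 1.0 h in it on average |

- the set-up with the highest amount of target at the outlet or at the end, in percent of the substrate and other conformer together put in ("none" if the first two lie within 2 percentage points) (Monday's / Thursday's / Wednesday's / Saturday's / none)
- amount of target at the outlet or at the end, in percent of the substrate and other conformer together put in, Monday's
- amount of target at the outlet or at the end, in percent of the substrate and other conformer together put in, Thursday's
- amount of target at the outlet or at the end, in percent of the substrate and other conformer together put in, Wednesday's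
- amount of target at the outlet or at the end, in percent of the substrate and other conformer together put in, Saturday's

- Reagent was my limiting reagent, its charge standing below substrate and other conformer together. Target and isomer of the product drew on that one charge, so target in Wednesday's had a ceiling of 64.0%.
- I drew Wednesday's target curve from its start, where it climbed at 0.192 /min as a fraction of substrate and other conformer together.
- I left the height of its knee open below that ceiling.
- The tail I could reckon. Target gave reagent back at 0.545 /h, the backward constant of step 2.
- Each released reagent then met substrate and other conformer, which I held at their equilibrium ratio, and the other conformer's share of it came to 81.8%.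
- The product of the two was my leak constant, the rate at which target is lost for good once reagent is low: 0.446 /h.
- Its half-life, 1.55 h, was longer than the 0.0667 h relaxation half-life of substrate and other conformer, so holding them at equilibrium was fair for this tail.
- Over 0.500 h, I reckoned the leak to take 20.0% of the target.
- Target's side of the same split, applied to the whole reagent charge with the leak set aside, gave my estimate for Saturday's tank: 11.6%.
- The forecast named Thursday's, with 12% for Monday's, 26% for Thursday's, 20.5% for Wednesday's and 11.6% for Saturday's, and said of the late loss that “its released reagent is drained irreversibly into the isomer”.
- The simulation gave Thursday's, with 12.3% for Monday's, 27.5% for Thursday's, 20.5% for Wednesday's and 11.6% for Saturday's.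
- Thursday's target stood at 34.2% at 0.500 h and 27.5% at 1.0 h, where my leak gave 27.4%, so the best flask was already past its higher reading when worked up. For the neighbour, Thursday's left until 1.5 h, the leak carried 27.5% forward to 22.0%. That flask read 22.1% target, with isomer of the product at 41.4%.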